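The data are calculated for substances that don't exist; scatter was added.

Target and isomer of the product A behave like two bowls joined by a narrow pipe: each first holds what its own tap delivers, and later also what the pipe has passed between them. I take starting material as the tap of target and other conformer as the tap of the isomer.

the same everywhere: starting material 10 mM
- north-east: other conformer 1.7 mM; run made earlier
- north: other conformer 3.8 mM; run made earlier
- flask: other conformer 2.50 mM; time 50 min

| run | time / min | target / % | isomer of the product A / % | starting material / % |
|---|---|---|---|---|
| north-east | 1.50 | 20.2 | 14.5 | 20.6 |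
| north-east | 5.00 | 31.0 | 35.3 | 9.8 |
| north-east | 8.00 | 32.5 | 47.2 | 4.7 |
| north-east | 12.0 | 32.6 | 55.2 | 2.5 |
| north-east | 20.0 | 31.8 | 62.1 | 0.5 |
| north-east | 25.0 | 31.7 | 61.9 | 0 |
| north-east | 30.0 | 31.5 | 62.7 | 0.2 |
| north | 1.50 | 19.0 | 22.0 | 19.0 |
| north | 5.00 | 31.1 | 38.7 | 8.3 |
| north | 8.00 | 32.5 | 48.8 | 4.4 |
| north | 12.0 | 31.9 | 56.5 | 1.4 |
| north | 20.0 | 31.1 | 62.1 | 0.6 |
| north | 25.0 | 30.8 | 62.4 | 0.1 |
| north | 30.0 | 31.6 | 62.2 | 0 |

(readings scatter by 0.3 percentage points)

1. share of target in target plus isomer of the product A at 5.0 s
2. share of target in target plus isomer of the product A at 50 min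
3. which of target and isomer of the product A there is more of at 50 min

The first extreme is a shut pipe, kinetic control. At 1.50 min the isomer-to-target ratio climbs from 0.718 in the north-east run to 1.16 in the north run, while c(other conformer)/c(starting material) goes from 0.170 to 0.380. So each unit of that charge ratio adds 2.10. Reading this as the ratio of the taps, I estimate that the flask, at 0.250, starts near a target share of 65.6%.

The second extreme is an open pipe, thermodynamic control. Despite their different charges, the runs stand at 33.4% and 33.7% at 30.0 min. Their pooled value, 33.6%, I call the end share: target over target plus isomer once the exchange has stopped moving it.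

The real flask travels from the first extreme to the second. The north-east share reads 46.8% at 5.00 min and 37.1% at 12.0 min, so between these two readings its gap to the end share halves in about 3.71 min. Since 5.0 s is far shorter than that, I put the early share a little under 65.6%. Since 50 min holds 13.5 such half-times, I put the late share at 33.6%, which is less than half, with the isomer ahead.

The forecast gives 80%, 33.5% and isomer of the product A ahead, observing that “the target drifts little, if at all”.

The flask gives 60.4% at 5.0 s and 33.3% at 50 min, with isomer of the product A ahead at 62.7% against 31.3% of target. With the path from target to isomer of the product A struck out both ways, the flask's share at that time is 74.3%.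

    target ⇌ isomer of the product B (K = 0.190, k = 0.00160 s⁻¹)
    starting material ⇌ other conformer (K = 0.170, k = 0.00180 s⁻¹)
    starting material → target (k = 0.0100 s⁻¹)
    other conformer → isomer of the product A (k = 0.0210 s⁻¹)
    target ⇌ isomer of the product A (K = 2.00, k = 0.00510 s⁻¹)
    starting material ⇌ dormant form (K = 1.80, k = 0.110 s⁻¹)

Carried to the neighbour flask with 4.0 mM of starting material, where isomer of the product B stands at 5.96% of the charge at 50 min, the end share puts target at 31.6% of the charge, and that flask holds 31.3%.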